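(The earlier runs and the new flask come from a simulation with made-up constants; the scatter is artificial.)

**Working catalyst.** If L took D one for one, I reasoned, the catalyst still turning Q over in a flask was c_D − c_L, and I reckoned with that difference. No earlier run varied either charge, so this remained my assumption.

the same everywhere: Q 0.12 M (fed, over 50 s)

| charge | D | L | remark | time |
|---|---|---|---|---|
| dusk | 7.4 mM | 1.5 mM | run made earlier |  |
| ash | 4.9 mM | 1.5 mM |  | 3.0 min |
| maple | 4.9 mM | 2.5 mM |  | 3.0 min |
| cedar | 4.9 mM | 4.0 mM |  | 3.0 min |

dusk run (percent of the Q charged)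

| time / s | X / % | Q / % |
|---|---|---|
| 10.0 | 0.8 | 19.3 |
| 15.0 | 0.9 | 28.7 |
| 30.0 | 3.9 | 55.3 |
| 50.0 | 11.0 | 87.6 |
| 60.0 | 14.8 | 83.6 |

(each reading ± 0.3 percentage points)

- the numbers in the tables scatter with a standard deviation of 0.3 percentage points
- percentages count the whole charge, also what has not yet gone in
- no earlier run changes the charge of D; that part of a forecast is a guess
- "hardly changes" means that all values lie within two and a half points (for a concentration: within two and a half percent of the largest)

* [X] at the end for ash, maple, cedar, in this order
* how the row runs (falls all the way / rises all the way / hardly changes / rises, then falls / falls, then rises)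

**The constant.** In dusk, X rose by 3.8 percentage points between 50.0 s and 60.0 s, while Q stood near 85.6 %. I read from this a pseudo-first-order constant of 0.00444 s⁻¹, a reading that carries the scatter of 0.3 points. By that difference, dusk's working catalyst was 5.90 mM, so I took the rate constant per working catalyst as 0.752 M⁻¹ s⁻¹.

**The curve.** For ash, I took a working catalyst of 3.40 mM, which gave a constant k of 0.00256 s⁻¹. By my reckoning, ash's X curve left the origin flat, with c_Q still near zero, and climbed with the square of time to a knee at 50 s, where X reached 6.40 %. Beyond the knee it bent into an exponential, as if the charge had gone in at mid-feed, and ran towards a level of 0.12 M. By this estimate it came to 0.0600 M at 4.93 min, later than 3.0 min, so I expected ash to be stopped on the rising part.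

**The row.** With t the time since mid-feed, 155 s at the end, I used c_X = c_charge(1 − exp(−kt)). Ash gave 0.0393 M. Maple, with 2.40 mM working, gave 0.0293 M. Cedar, with 0.900 mM working, a quarter of ash's, gave 0.0120 M. I expected a steady fall.

**The result.** The forecast stood at 0.0462 M, 0.0458 M and 0.0452 M, hardly changes, on the view that “L seems to hold or consume about one Q each, without touching the catalysis”. The flasks gave 0.0407 M, 0.0301 M and 0.0123 M: falls all the way.

    Q + D ⇌ G (K = 3.90 M⁻¹, k = 5.80 M⁻¹ s⁻¹)
    G → D + X (k = 0.320 s⁻¹)
    D + L → E (k = 120 M⁻¹ s⁻¹)

At 3.00 min, E held 30.6 %, 51.0 % and 81.6 % of the D charged in ash, maple and cedar, with L at 0 %, 0 % and 0 % of its own charge. Used once more on cedar, the constant per working catalyst gives k = 6.77 × 10⁻⁴ s⁻¹, and so Q at 30.1 % of the charge at 30.0 min; cedar held 25.7 %.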